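## Retrosynthetic overview
1. The target comes from its 7,7''-di-O-benzyl ether by a neutral hydrogenolysis as the last step.
2. Both O1–C2 bonds are cut at once and the C3–C3'' bond is kept. This leads to an acyclic Cα–Cα'-linked "bichalcone", a 2,3-bis(4-methoxybenzylidene)-1,4-diaryl-1,4-diketone, matching the chalcone-dimer-then-heterocyclisation order presumed in the plant.
3. The bichalcone comes from a 1,4-diaryl-1,4-butanedione and two 4-methoxybenzaldehyde units by a double Claisen–Schmidt condensation.
4. The diketone comes from oxidative Cα–Cα dimerisation of 4-O-benzyl-6-O-methylphloroacetophenone, which is made from phloroacetophenone.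
5. Ring order: the A and B rings are bought. The two pyranone C rings are the only rings made, one after the other in one flask, and all four stereocentres are set there.

Assumption: one of the two thiourea pseudo-enantiomers, quinidine- or quinine-derived, is taken to give the (2S) sense on this new substrate, by analogy only. Both are commercial, and a pilot run shows which to use.

## Route

Step 1
Reactants: 1 2',4',6'-trihydroxyacetophenone
Product: 3 1-[4-(benzyloxy)-2-hydroxy-6-methoxyphenyl]ethanone, via 4-O-benzyl phloroacetophenone 2 (not isolated)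
Conditions: BnBr (1.0 equiv), K2CO3 (1.1 equiv), acetone, 56 °C, 6 h; then MeI (1.1 equiv), K2CO3 (1.2 equiv), 45 °C, 16 h
Reagents that add atoms: benzyl bromide BrCc1ccccc1; iodomethane CI
Why: Two sequential Williamson etherifications ranked by acidity, in which the free and most acidic 4-OH is benzylated first, then one of the two equivalent ortho OH groups is methylated, and the last OH stays locked in the C=O hydrogen bond and resists alkylation (no stereocentre).

Step 2
Reactants: 3 1-[4-(benzyloxy)-2-hydroxy-6-methoxyphenyl]ethanone (2 equiv incorporated)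
Product: 6 1,4-bis[4-(benzyloxy)-2-hydroxy-6-methoxyphenyl]butane-1,4-dione, via bis-TMS enol silane 4 (not isolated), via bis(aryl-OTMS) diketone 5 (not isolated)
Conditions: TMSOTf (2.4 equiv), Et3N (3 equiv), CH2Cl2, 0 °C; pentane filtration and solvent switch; Cu(OTf)2 (1.1 equiv), Cu2O (0.6 equiv), MeCN, 0 °C to rt; 10% aq citric acid, THF, rt
Reagents that add atoms: trimethylsilyl trifluoromethanesulfonate C[Si](C)(C)OS(=O)(=O)C(F)(F)F (its silicon groups sit only in 4 and 5)
Why: Soft enolisation masks the phenol and gives the enol silane, whose one-electron oxidation by Cu(II) releases a primary α-keto radical that dimerises (oxidative enol-silane homocoupling) to the 1,4-diketone, and the labile ArO–TMS bonds fall off in the mild acidic work-up (no stereocentre).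

Step 3
Reactants: 6 1,4-bis[4-(benzyloxy)-2-hydroxy-6-methoxyphenyl]butane-1,4-dione; 7 4-methoxybenzaldehyde (3 equiv used, 2 incorporated)
Product: 9 (2E,3E)-1,4-bis[4-(benzyloxy)-2-hydroxy-6-methoxyphenyl]-2,3-bis(4-methoxybenzylidene)butane-1,4-dione, via mono-benzylidene diketone 8 (not isolated)
Conditions: KOH (50% aq, 20 equiv), EtOH, rt to 40 °C, 72 h, dark; pour into ice-cold 1 M HCl (pH 5), cold extraction
Reagents that add atoms: none
Why: Double Claisen–Schmidt aldol condensation (E1cB dehydration), where the diaryl diketone has only the two internal CH2 groups to enolise, the CH2 of 8 is additionally allylic, the high pH holds the product ring-open as its bis-phenolate, and the E,E geometry (anisyl trans to aroyl) is the thermodynamic one.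

Step 4
Reactants: 9 (2E,3E)-1,4-bis[4-(benzyloxy)-2-hydroxy-6-methoxyphenyl]-2,3-bis(4-methoxybenzylidene)butane-1,4-dione
Product: 11 (2S,3R,2''S,3''R)-7,7''-bis(benzyloxy)-5,5''-dimethoxy-2,2''-bis(4-methoxyphenyl)-3,3''-bichroman-4,4''-dione, via monocyclised flavanone-chalcone 10 (not isolated)
Conditions: quinidine- or quinine-derived 1-[3,5-bis(trifluoromethyl)phenyl]-3-(6'-methoxy-9-epi-cinchonan-9-yl)thiourea (20 mol %, the pseudo-enantiomer that delivers (2S,2''S)-11), toluene (0.05 M), −10 °C, 72 h, dark; then TsOH·H2O (0.3 equiv), 40 °C, 6 h; chromatography, then recrystallisation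
Reagents that add atoms: none
Why: Proposed new method: a double chalcone-isomerase-type 6-endo-trig oxa-Michael addition in which the quinuclidine nitrogen deprotonates the chelated 2'-OH while the thiourea hydrogen-bonds the enone carbonyl, so each phenoxide adds to the catalyst-chosen face of its anisylidene carbon and fixes C2 and C2'' as S; the acid then stops the amine and equilibrates C3 and C3'' through the enols, without C2–O cleavage, to the diequatorial 2,3-trans arrangement, which for 2S means 3R; because two identical catalyst-controlled events are needed, errors collect mainly in the separable meso-type (2S,2''R) isomer and the ee of the C2-symmetric product is amplified (Horeau effect, for example 9:1 per event gives about 98% ee); the closest known reaction type is the cinchona-thiourea-catalysed asymmetric cyclisation of 2'-hydroxychalcones and alkylidene β-keto esters to flavanones.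

Step 5
Reactants: 11 (2S,3R,2''S,3''R)-7,7''-bis(benzyloxy)-5,5''-dimethoxy-2,2''-bis(4-methoxyphenyl)-3,3''-bichroman-4,4''-dione
Product: 12 4',4''',5,5''-tetramethylchamaejasmin
Conditions: H2 (1 atm), 10% Pd/C, EtOAc–THF, rt, stopped after 2 equiv H2
Reagents that add atoms: none
Why: Catalytic hydrogenolysis of the two aryl benzyl ethers under neutral conditions, with no acid or base present to trigger retro-oxa-Michael opening or enolisation, so all four stereocentres, the ketones and the ring C2–O bonds are left untouched.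

## Compound list
1 | 2',4',6'-trihydroxyacetophenone | CC(=O)c1c(O)cc(O)cc1O | starting material
2 | 1-[4-(benzyloxy)-2,6-dihydroxyphenyl]ethanone | CC(=O)c1c(O)cc(OCc2ccccc2)cc1O | intermediate
3 | 1-[4-(benzyloxy)-2-hydroxy-6-methoxyphenyl]ethanone | CC(=O)c1c(O)cc(OCc2ccccc2)cc1OC | intermediate
4 | {1-[4-(benzyloxy)-2-methoxy-6-(trimethylsilyloxy)phenyl]ethenyloxy}trimethylsilane | C=C(O[Si](C)(C)C)c1c(O[Si](C)(C)C)cc(OCc2ccccc2)cc1OC | intermediate
5 | 1,4-bis[4-(benzyloxy)-2-methoxy-6-(trimethylsilyloxy)phenyl]butane-1,4-dione | O=C(CCC(=O)c1c(O[Si](C)(C)C)cc(OCc2ccccc2)cc1OC)c1c(O[Si](C)(C)C)cc(OCc2ccccc2)cc1OC | intermediate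
6 | 1,4-bis[4-(benzyloxy)-2-hydroxy-6-methoxyphenyl]butane-1,4-dione | O=C(CCC(=O)c1c(O)cc(OCc2ccccc2)cc1OC)c1c(O)cc(OCc2ccccc2)cc1OC | intermediate
7 | 4-methoxybenzaldehyde | COc1ccc(C=O)cc1 | starting material
8 | (2E)-1,4-bis[4-(benzyloxy)-2-hydroxy-6-methoxyphenyl]-2-(4-methoxybenzylidene)butane-1,4-dione | O=C(c1c(O)cc(OCc2ccccc2)cc1OC)/C(=C/c1ccc(OC)cc1)CC(=O)c1c(O)cc(OCc2ccccc2)cc1OC | intermediate
9 | (2E,3E)-1,4-bis[4-(benzyloxy)-2-hydroxy-6-methoxyphenyl]-2,3-bis(4-methoxybenzylidene)butane-1,4-dione | O=C(c1c(O)cc(OCc2ccccc2)cc1OC)/C(=C/c1ccc(OC)cc1)/C(=C\c1ccc(OC)cc1)C(=O)c1c(O)cc(OCc2ccccc2)cc1OC | intermediate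
10 | (2S,3R)-7-(benzyloxy)-3-{(1E)-3-[4-(benzyloxy)-2-hydroxy-6-methoxyphenyl]-1-(4-methoxyphenyl)-3-oxoprop-1-en-2-yl}-5-methoxy-2-(4-methoxyphenyl)chroman-4-one | COc1ccc([C@H]2Oc3cc(OCc4ccccc4)cc(OC)c3C(=O)[C@@H]2/C(=C\c2ccc(OC)cc2)C(=O)c2c(O)cc(OCc3ccccc3)cc2OC)cc1 | intermediate
11 | (2S,3R,2''S,3''R)-7,7''-bis(benzyloxy)-5,5''-dimethoxy-2,2''-bis(4-methoxyphenyl)-3,3''-bichroman-4,4''-dione | COc1ccc([C@H]2Oc3cc(OCc4ccccc4)cc(OC)c3C(=O)[C@@H]2[C@H]2C(=O)c3c(OC)cc(OCc4ccccc4)cc3O[C@@H]2c2ccc(OC)cc2)cc1 | intermediate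
12 | 4',4''',5,5''-tetramethylchamaejasmin, (2S,3R,2''S,3''R)-7,7''-dihydroxy-5,5''-dimethoxy-2,2''-bis(4-methoxyphenyl)-3,3''-bichroman-4,4''-dione | COc1ccc([C@H]2Oc3cc(O)cc(OC)c3C(=O)[C@@H]2[C@H]2C(=O)c3c(OC)cc(O)cc3O[C@@H]2c2ccc(OC)cc2)cc1 | target

## Summary
Total step count: 5. Longest linear sequence: 5 steps, from 1 to 12.

## Steps most likely to fail

**Step 4.** The catalyst has never seen this hindered, cross-conjugated diene-dione. The risks are:
- slow turnover,
- racemic background closure,
- a mismatched second closure,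
- loss of ee through reversibility.

The fallback reverses the order of events: the ring is closed on the monomer and the C3–C3'' bond is made afterwards. It sets out from 3 and 7. KOH/EtOH Claisen–Schmidt condensation gives (E)-1-[4-(benzyloxy)-2-hydroxy-6-methoxyphenyl]-3-(4-methoxyphenyl)prop-2-en-1-one F1. The better-precedented cinchona-thiourea cyclisation of this simple chalcone gives (2S)-7-(benzyloxy)-5-methoxy-2-(4-methoxyphenyl)chroman-4-one F2, which is recrystallised to high ee. TMSOTf/Et3N then gives, without a free enolate and so without ring opening, (2S)-7-(benzyloxy)-5-methoxy-2-(4-methoxyphenyl)-4-(trimethylsilyloxy)-2H-chromene F3. Cu(OTf)2/Cu2O homocoupling joins two C3 radicals, each anti to its own 2-aryl group. Two (2S) units can therefore only give the (2S,3R,2''S,3''R) dimer, and the fallback comes back to the route at 11.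

**Step 3.** The second condensation may stall. Intermediate 8 may drift to the ene-dione or a furan. Product 9 may close racemically during acidification. The fallback separates C–C bond formation from elimination by using Lewis-acid chemistry. It sets out from 6. TMSOTf (4.5 equiv)/Et3N gives (1Z,3Z)-1,4-bis[4-(benzyloxy)-2-methoxy-6-(trimethylsilyloxy)phenyl]-1,4-bis(trimethylsilyloxy)buta-1,3-diene F4. A TMSOTf-catalysed double Mukaiyama aldol with commercial 4-methoxybenzaldehyde dimethyl acetal at −78 °C, followed by mild acidic work-up, gives 1,4-bis[4-(benzyloxy)-2-hydroxy-6-methoxyphenyl]-2,3-bis[methoxy(4-methoxyphenyl)methyl]butane-1,4-dione F5 as a diastereomer mixture. A short KOH/EtOH treatment (E1cB) with a cold acid quench removes the two methoxy groups, and the fallback comes back at 9.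

**Step 2.** The very electron-rich arene may compete for the oxidant and give aryl coupling. The enol silane may simply hydrolyse back to 3. The product may undergo Paal–Knorr closure to a furan. The fallback gives up transient masking and radical-cation chemistry in favour of an isolated protecting group and a preformed lithium enolate. It sets out from 3. NaH/MOMCl in DMF gives 1-[4-(benzyloxy)-2-methoxy-6-(methoxymethoxy)phenyl]ethanone F6. LDA in THF at −78 °C followed by CuCl2 in DMF gives 1,4-bis[4-(benzyloxy)-2-methoxy-6-(methoxymethoxy)phenyl]butane-1,4-dione F7. Catalytic HCl in MeOH at 40 °C frees the two phenols, and the fallback comes back at 6.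

## Further compounds
F1 | step 4 | (E)-1-[4-(benzyloxy)-2-hydroxy-6-methoxyphenyl]-3-(4-methoxyphenyl)prop-2-en-1-one | COc1ccc(/C=C/C(=O)c2c(O)cc(OCc3ccccc3)cc2OC)cc1
F2 | step 4 | (2S)-7-(benzyloxy)-5-methoxy-2-(4-methoxyphenyl)chroman-4-one | COc1ccc([C@H]2Oc3cc(OCc4ccccc4)cc(OC)c3C(=O)C2)cc1
F3 | step 4 | (2S)-7-(benzyloxy)-5-methoxy-2-(4-methoxyphenyl)-4-(trimethylsilyloxy)-2H-chromene | COc1ccc([C@H]2Oc3cc(OCc4ccccc4)cc(OC)c3C(O[Si](C)(C)C)=C2)cc1
F4 | step 3 | (1Z,3Z)-1,4-bis[4-(benzyloxy)-2-methoxy-6-(trimethylsilyloxy)phenyl]-1,4-bis(trimethylsilyloxy)buta-1,3-diene | C[Si](C)(C)O/C(c1c(O[Si](C)(C)C)cc(OCc2ccccc2)cc1OC)=C\C=C(/O[Si](C)(C)C)c1c(O[Si](C)(C)C)cc(OCc2ccccc2)cc1OC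
F5 | step 3 | 1,4-bis[4-(benzyloxy)-2-hydroxy-6-methoxyphenyl]-2,3-bis[methoxy(4-methoxyphenyl)methyl]butane-1,4-dione (diastereomer mixture) | O=C(c1c(O)cc(OCc2ccccc2)cc1OC)C(C(OC)c1ccc(OC)cc1)C(C(OC)c1ccc(OC)cc1)C(=O)c1c(O)cc(OCc2ccccc2)cc1OC
F6 | step 2 | 1-[4-(benzyloxy)-2-methoxy-6-(methoxymethoxy)phenyl]ethanone | CC(=O)c1c(OCOC)cc(OCc2ccccc2)cc1OC
F7 | step 2 | 1,4-bis[4-(benzyloxy)-2-methoxy-6-(methoxymethoxy)phenyl]butane-1,4-dione | O=C(CCC(=O)c1c(OCOC)cc(OCc2ccccc2)cc1OC)c1c(OCOC)cc(OCc2ccccc2)cc1OC
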